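## Retrosynthetic overview

1. Target 11 comes from α-epoxide 9. The C4=C5 alkene is carried as an oxirane and released last by stereospecific deoxygenation. The C2 acetate comes from selective acetylation of the C1,C2-diol 8.
2. Diol 8 comes from alkene 6 by syn-dihydroxylation on the face opposite the C3/C6 benzoates and the oxirane. This sets C1 and C2.
3. Tribenzoate 6 comes from triol 5, and 5 from vinyl iodide 4. The C1–C7 bond is made by Pd cross-coupling with a hydroxymethyl donor.
4. Epoxy diol 4 comes from bromohydrin 3, 3 from cis-dihydrodiol 2, and 2 from iodobenzene 1 by enzymatic arene cis-dihydroxylation. The enzyme sets C6 and the relay centre C5, and C3 follows by anti addition.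
5. Rings: the carbocycle is the dearomatised ring of 1, so no ring-closing C–C step is needed. The oxirane is closed in step 3 and removed in step 8. The phenyl rings arrive with benzoyl chloride.

**Convention:** target locants are used for all intermediates. C1 carries OH and C7H2OBz, C2 carries OAc, C3 carries OBz, C4=C5 is the alkene, and C6 carries OBz. The β face is the face of C1-OH and C2-OAc. The α face is the face of the C3 and C6 oxygens.

**Assumption:** the culture medium of the whole-cell biotransformation (glucose feed, salts, inducer) counts as part of the catalyst system, not as a starting material.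

## Route

**Step 1**
Reactants: 1 iodobenzene
Product: 2 (1S,2S)-3-iodocyclohexa-3,5-diene-1,2-diol
Conditions: E. coli JM109(pDTG601A) whole cells expressing toluene dioxygenase (Rieske non-haem iron arene dioxygenase, oxidoreductase class, EC 1.14.12.11), IPTG, air, glucose feed, mineral salts medium pH 6.8–7.0, 35 °C; EtOAc extraction
Reagents that add atoms: dioxygen O=O
Why: In this enzymatic arene cis-dihydroxylation the dioxygenase adds both oxygens of O2 to one face of the ortho,meta bond next to the large iodine substituent of the achiral arene, so this catalytic asymmetric step creates the first two stereocentres (>98% ee), the carbinol next to C–I being C6 of the target and its neighbour the relay centre C5.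

**Step 2**
Reactants: 2 (1S,2S)-3-iodocyclohexa-3,5-diene-1,2-diol
Product: 3 (1S,2R,3R,4S)-3-bromo-6-iodocyclohex-5-ene-1,2,4-triol
Conditions: NBS (1.05 equiv), THF/H2O 4:1, 0 °C → rt, dark
Reagents that add atoms: N-bromosuccinimide O=C1CCC(=O)N1Br; water O
Why: In this regio- and diastereoselective bromohydrin formation (electrophilic anti addition) iodine deactivates its own double bond, so electrophilic bromine is taken up by the unsubstituted C3=C4 alkene on the β face opposite the two hydroxyls and water attacks the allylic carbon C3 from the α face, which sets C3–O cis to C6–O and places C4–Br trans to C5–OH.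

**Step 3**
Reactants: 3 (1S,2R,3R,4S)-3-bromo-6-iodocyclohex-5-ene-1,2,4-triol
Product: 4 (1R,2S,5S,6S)-3-iodo-7-oxabicyclo[4.1.0]hept-3-ene-2,5-diol
Conditions: NaOMe (1.05 equiv), THF/MeOH, 0 °C
Reagents that add atoms: none
Why: In this intramolecular Williamson (SN2) epoxide closure the C5 oxygen, the more acidic vicinal-diol oxygen and truly trans-diaxial to bromine, displaces bromide with inversion at C4 to give the non-allylic α-oxirane that masks the future C4=C5 alkene, and the two remaining hydroxyls are cis to the oxirane oxygen and therefore cannot start a Payne migration.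

**Step 4**
Reactants: 4 (1R,2S,5S,6S)-3-iodo-7-oxabicyclo[4.1.0]hept-3-ene-2,5-diol
Product: 5 (1R,2R,5S,6S)-3-(hydroxymethyl)-7-oxabicyclo[4.1.0]hept-3-ene-2,5-diol
Conditions: Bu3SnCH2OH (1.3 equiv), Pd(PPh3)4 (5 mol %), degassed 1,4-dioxane, 90 °C
Reagents that add atoms: (tributylstannyl)methanol OC[Sn](CCCC)(CCCC)CCCC
Why: In this Stille (Migita–Kosugi–Stille) hydroxymethylation the vinyl iodide adds oxidatively to Pd(0) far faster than any other group reacts, the α-oxygenated CH2OH group is transferred in preference to butyl under neutral conditions that leave free hydroxyls and the non-allylic oxirane alone, and no stereocentre is involved.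

**Step 5**
Reactants: 5 (1R,2R,5S,6S)-3-(hydroxymethyl)-7-oxabicyclo[4.1.0]hept-3-ene-2,5-diol
Product: 6 [(1R,2R,5S,6S)-2,5-bis(benzoyloxy)-7-oxabicyclo[4.1.0]hept-3-en-3-yl]methyl benzoate
Conditions: BzCl (4 equiv), pyridine, DMAP (cat.), CH2Cl2, 0 °C → rt
Reagents that add atoms: benzoyl chloride O=C(Cl)c1ccccc1
Why: This exhaustive DMAP-catalysed O-acylation installs the three benzoates of the target on C3-O, C6-O and C7-O in one operation with retention everywhere because only O–H bonds are broken, and the oxirane is inert under these conditions.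

**Step 6**
Reactants: 6 [(1R,2R,5S,6S)-2,5-bis(benzoyloxy)-7-oxabicyclo[4.1.0]hept-3-en-3-yl]methyl benzoate
Product: 8 [(1S,2S,3S,4S,5S,6R)-2,5-bis(benzoyloxy)-3,4-dihydroxy-7-oxabicyclo[4.1.0]heptan-3-yl]methyl benzoate, via cyclic osmate ester 7 (not isolated)
Conditions: OsO4 (5–10 mol %), NMO (2 equiv), citric acid (0.75 equiv), acetone/t-BuOH/H2O, rt, 24–48 h
Reagents that add atoms: osmium tetroxide O=[Os](=O)(=O)=O; N-methylmorpholine N-oxide C[N+]1([O-])CCOCC1; water O
Why: In this Upjohn syn-dihydroxylation the only alkene left reacts in a [3+2] fashion from the β face, because both allylic benzoates and the oxirane oxygen shield the α face (attack anti to allylic oxygen), which sets C1-OH and C2-OH cis to each other and trans to the C3 and C6 benzoates, while the slightly acidic citrate medium speeds turnover on the electron-poor alkene and suppresses benzoate migration.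

**Step 7**
Reactants: 8 [(1S,2S,3S,4S,5S,6R)-2,5-bis(benzoyloxy)-3,4-dihydroxy-7-oxabicyclo[4.1.0]heptan-3-yl]methyl benzoate
Product: 9 [(1S,2S,3S,4S,5R,6R)-4-acetoxy-2,5-bis(benzoyloxy)-3-hydroxy-7-oxabicyclo[4.1.0]heptan-3-yl]methyl benzoate
Conditions: Ac2O (1.5 equiv), pyridine, DMAP (5 mol %), CH2Cl2, 0 °C → rt
Reagents that add atoms: acetic anhydride CC(=O)OC(C)=O
Why: In this chemoselective acylation the secondary C2-OH is esterified while the tertiary, fully flanked C1-OH does not react under these mild conditions, and no stereocentre is touched.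

**Step 8**
Reactants: 9 [(1S,2S,3S,4S,5R,6R)-4-acetoxy-2,5-bis(benzoyloxy)-3-hydroxy-7-oxabicyclo[4.1.0]heptan-3-yl]methyl benzoate
Product: 11 [(1R,2S,5R,6S)-6-acetoxy-2,5-bis(benzoyloxy)-1-hydroxycyclohex-3-en-1-yl]methyl benzoate, via β-episelenide 10 (not isolated)
Conditions: Ph3P=Se (1.5–2 equiv), CF3CO2H (1.5–2 equiv), CH2Cl2, 0 °C → rt, dark
Reagents that add atoms: none
Why: In this stereospecific epoxide deoxygenation by oxygen–selenium exchange the acid-activated oxirane is opened anti by the soft selenium atom, phosphorus moves to oxygen and the selenolate closes with a second inversion to episelenide 10, which extrudes selenium spontaneously to give the cis alkene strictly between C4 and C5, while C1, C2, C3 and C6 are untouched because both flanking benzoates are cis to the oxirane oxygen and cannot participate.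

## Compound list

1 | iodobenzene | Ic1ccccc1 | starting material
2 | (1S,2S)-3-iodocyclohexa-3,5-diene-1,2-diol | IC1=CC=C[C@H](O)[C@@H]1O | intermediate
3 | (1S,2R,3R,4S)-3-bromo-6-iodocyclohex-5-ene-1,2,4-triol (C3-OH α, C4-Br β, C5-OH α, C6-OH α) | IC1=C[C@H](O)[C@@H](Br)[C@H](O)[C@@H]1O | intermediate
4 | (1R,2S,5S,6S)-3-iodo-7-oxabicyclo[4.1.0]hept-3-ene-2,5-diol (oxirane O and both OH on the α face) | IC1=C[C@H](O)[C@@H]2O[C@@H]2[C@@H]1O | intermediate
5 | (1R,2R,5S,6S)-3-(hydroxymethyl)-7-oxabicyclo[4.1.0]hept-3-ene-2,5-diol | OCC1=C[C@H](O)[C@@H]2O[C@@H]2[C@@H]1O | intermediate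
6 | [(1R,2R,5S,6S)-2,5-bis(benzoyloxy)-7-oxabicyclo[4.1.0]hept-3-en-3-yl]methyl benzoate | O=C(c1ccccc1)OCC1=C[C@H](OC(=O)c2ccccc2)[C@@H]2O[C@@H]2[C@@H]1OC(=O)c1ccccc1 | intermediate
7 | cyclic osmate(VI) ester of 8, Os bridging the β oxygens on C1 and C2 (not isolated) | O=[Os]1(=O)O[C@H]2[C@H](OC(=O)c3ccccc3)[C@@H]3O[C@@H]3[C@H](OC(=O)c3ccccc3)[C@@]2(COC(=O)c2ccccc2)O1 | intermediate
8 | [(1S,2S,3S,4S,5S,6R)-2,5-bis(benzoyloxy)-3,4-dihydroxy-7-oxabicyclo[4.1.0]heptan-3-yl]methyl benzoate | O[C@H]1[C@H](OC(=O)c2ccccc2)[C@@H]2O[C@@H]2[C@H](OC(=O)c2ccccc2)[C@]1(O)COC(=O)c1ccccc1 | intermediate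
9 | [(1S,2S,3S,4S,5R,6R)-4-acetoxy-2,5-bis(benzoyloxy)-3-hydroxy-7-oxabicyclo[4.1.0]heptan-3-yl]methyl benzoate | CC(=O)O[C@H]1[C@H](OC(=O)c2ccccc2)[C@@H]2O[C@@H]2[C@H](OC(=O)c2ccccc2)[C@]1(O)COC(=O)c1ccccc1 | intermediate
10 | β-episelenide, the 7-selenabicyclo[4.1.0]heptane analogue of 9 with Se on the face of C1-OH (not isolated) | CC(=O)O[C@H]1[C@H](OC(=O)c2ccccc2)[C@H]2[Se][C@H]2[C@H](OC(=O)c2ccccc2)[C@]1(O)COC(=O)c1ccccc1 | intermediate
11 | [(1R,2S,5R,6S)-6-acetoxy-2,5-bis(benzoyloxy)-1-hydroxycyclohex-3-en-1-yl]methyl benzoate (CNP0148821.1) | CC(=O)O[C@H]1[C@H](OC(=O)c2ccccc2)C=C[C@H](OC(=O)c2ccccc2)[C@]1(O)COC(=O)c1ccccc1 | target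

## Step count and risks

Total step count: 8. Longest linear sequence: 8 (fully linear from 1).

**Step 8.** The oxirane is hindered and flanked by two acyloxy groups, so it may react slowly or be opened by trifluoroacetate. The fallback sets out from 9 and comes back at 11. It replaces chalcogen exchange with a halohydrin–sulfonate reductive elimination. LiBr/AcOH in THF opens 9 trans-diaxially, with attack at C5 from the β face in the half-chair that keeps CH2OBz equatorial, and gives the bromohydrin F6. MsCl/Et3N at −10 °C sulfonylates its only secondary hydroxyl and gives the bromo mesylate F7. Zn dust with catalytic NaI in DMF at 60 °C then removes the anti Br and OMs to give 11. The mesylate is a far better leaving group than the C6 benzoate on the other side of the C–Br carbon.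

**Step 4.** Transfer of an sp3 group from tin to a polar, unprotected substrate may be slow, and tin residues are hard to separate from the triol. The fallback sets out from 4 and comes back at 5. It brings in C7 as carbon monoxide instead of as a stannane. Pd(OAc)2/PPh3, CO (1 atm), MeOH and Et3N at 50 °C convert 4 into the methyl enoate F1. DIBAL-H (5 equiv) in CH2Cl2/THF at −78 °C reduces the ester to the allylic alcohol 5 before the oxirane can react.

**Step 6.** The trisubstituted alkene carries three allylic benzoates, so it is electron-poor and the hindered osmate may hydrolyse slowly. The fallback sets out from 5 and comes back at 9. It moves the dihydroxylation ahead of the benzoylation, onto an electron-richer alkene.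
- TBSCl/imidazole in DMF gives the tris-TBS ether F2.
- OsO4/NMO attacks F2 from the β face, anti to the two α silyloxy groups and the oxirane, and gives the silylated diol F3.
- Ac2O/pyridine/DMAP acetylates only C2-OH and gives the silylated monoacetate F4.
- HF·pyridine in THF removes the three silyl groups under acidic conditions that disfavour acetyl migration and gives the acetate tetraol F5.
- F5 is benzoylated at once (BzCl, pyridine, DMAP) on its three non-tertiary hydroxyls to reach 9.

## Further compounds

F1 | step 4 | methyl (1R,2R,5S,6S)-2,5-dihydroxy-7-oxabicyclo[4.1.0]hept-3-ene-3-carboxylate | COC(=O)C1=C[C@H](O)[C@@H]2O[C@@H]2[C@@H]1O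
F2 | step 6 | tris(tert-butyldimethylsilyl) ether of 5 (C3-O, C6-O and C7-O silylated) | CC(C)(C)[Si](C)(C)OCC1=C[C@H](O[Si](C)(C)C(C)(C)C)[C@@H]2O[C@@H]2[C@@H]1O[Si](C)(C)C(C)(C)C
F3 | step 6 | C1,C2-β-diol of F2 (analogue of 8 with three OTBS in place of three OBz) | O[C@H]1[C@H](O[Si](C)(C)C(C)(C)C)[C@@H]2O[C@@H]2[C@H](O[Si](C)(C)C(C)(C)C)[C@]1(O)CO[Si](C)(C)C(C)(C)C
F4 | step 6 | C2-O-acetate of F3 | CC(=O)O[C@H]1[C@H](O[Si](C)(C)C(C)(C)C)[C@@H]2O[C@@H]2[C@H](O[Si](C)(C)C(C)(C)C)[C@]1(O)CO[Si](C)(C)C(C)(C)C
F5 | step 6 | desilylated F4, the C2-acetate with free C1-, C3-, C6- and C7-OH and the α-oxirane | CC(=O)O[C@H]1[C@H](O)[C@@H]2O[C@@H]2[C@H](O)[C@]1(O)CO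
F6 | step 8 | bromohydrin of 9 with C5-Br β and C4-OH α, all other groups as in 9 | CC(=O)O[C@H]1[C@H](OC(=O)c2ccccc2)[C@H](O)[C@@H](Br)[C@H](OC(=O)c2ccccc2)[C@]1(O)COC(=O)c1ccccc1
F7 | step 8 | C4-O-methanesulfonate of F6 | CC(=O)O[C@H]1[C@H](OC(=O)c2ccccc2)[C@H](OS(C)(=O)=O)[C@@H](Br)[C@H](OC(=O)c2ccccc2)[C@]1(O)COC(=O)c1ccccc1
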